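**Retrosynthetic overview**

1. The target comes from silyl ether 17 by desilylation. The pyran ring of 17 is closed last, at O1–C8a, by intramolecular palladium-catalysed aryl etherification of the (Z)-alkenyl tertiary alcohol 16, which leaves the carbinol configuration untouched. 16 comes from (S)-propargylic alcohol 12 and aryl iodide 14 by Sonogashira coupling and semi-hydrogenation.
2. 12 comes from allylic alcohol 8 by Sharpless epoxidation, chlorination and base-induced double elimination. 8 already holds all twenty terpenoid carbons and the ring stereocentre.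
3. 8 comes from aldehyde 6 by Wolff–Kishner reduction. 6 comes from a catalytic enantioselective Diels–Alder reaction of methacrolein with the terminal diene of the acyclic tetraene 4, made from farnesyl acetate by allylic oxidation and methylenation.
4. Enabling feature: in the 2,6,6-trimethylcyclohex-2-enyl ring the C2=C3 double bond lies opposite the C5–C6 bond, the stereocentre C1 sits between olefinic C2 and quaternary C6, and one of the two methyl groups on C6 can enter as the formyl group of an activated dienophile. The ring is thus a cyclohexene retron (diene C1–C2–C3–C4, dienophile C5–C6).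
5. Ring order: cyclohexene ring first (step 4), pyran ring of the chromene last (step 12); the benzene ring is bought.

Key step: step 4

Assumptions: 4-bromo-3-iodophenol (13) is taken as a catalogue compound; the (S)-configured catalyst in step 4 is assigned from the accepted binding model for 2-substituted acroleins, and its mirror image would be used if the facial sense or the endo/exo mode proved opposite.

**Route**

Step 1
Reactants: 1 (2E,6E)-farnesyl acetate
Product: 2 (2E,6E,10E)-12-hydroxy-3,7,11-trimethyldodeca-2,6,10-trien-1-yl acetate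
Conditions: SeO2 (0.2 equiv), t-BuOOH (70% aq.), salicylic acid (cat.), CH2Cl2, 0 °C to rt
Reagents that add atoms: selenium dioxide O=[Se]=O (catalytic oxygen carrier); tert-butyl hydroperoxide CC(C)(C)OO (terminal oxidant)
Why: The SeO2/t-BuOOH allylic oxidation (ene reaction, then [2,3]-sigmatropic shift) should pick the (E)-methyl group of the terminal, least hindered trisubstituted alkene and give the (E)-allylic alcohol.

Step 2
Reactants: 2 (2E,6E,10E)-12-hydroxy-3,7,11-trimethyldodeca-2,6,10-trien-1-yl acetate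
Product: 3 (2E,6E,10E)-3,7,11-trimethyl-12-oxododeca-2,6,10-trien-1-yl acetate
Conditions: MnO2 (excess), CH2Cl2, rt
Reagents that add atoms: none
Why: MnO2 oxidation of a primary allylic alcohol should give the (E)-enal without touching the acetate or the alkene geometry.

Step 3
Reactants: 3 (2E,6E,10E)-3,7,11-trimethyl-12-oxododeca-2,6,10-trien-1-yl acetate
Product: 4 (2E,6E,10E)-3,7,11-trimethyltrideca-2,6,10,12-tetraen-1-yl acetate
Conditions: Ph3PCH3Br, KN(SiMe3)2, THF, 0 °C; then 3, −78 to 0 °C
Reagents that add atoms: methyltriphenylphosphonium bromide C[P+](c1ccccc1)(c1ccccc1)c1ccccc1.[Br-]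
Why: Wittig methylenation of the enal should give the (E)-3-methyl-1,3-diene terminus with the C10=C11 geometry kept, since the ylide adds to the aldehyde much faster than to the acetate at low temperature.

Step 4
Reactants: 4 (2E,6E,10E)-3,7,11-trimethyltrideca-2,6,10,12-tetraen-1-yl acetate; 5 methacrolein
Product: 6 (2E,6E)-9-[(1R,6S)-6-formyl-2,6-dimethylcyclohex-2-en-1-yl]-3,7-dimethylnona-2,6-dien-1-yl acetate (formyl group cis to the side chain)
Conditions: (S)-1-(2-methylphenyl)-3,3-diphenyltetrahydro-1H,3H-pyrrolo[1,2-c][1,3,2]oxazaborole (20 mol%), HN(SO2CF3)2 (18 mol%), CH2Cl2, −78 to −40 °C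
Reagents that add atoms: none
Why: The N-protonated oxazaborolidine binds methacrolein at boron (s-trans enal, formyl C–H···O contact) and lowers its LUMO for a concerted, strongly asynchronous normal-demand [4+2] cycloaddition with the s-cis C10–C13 diene of 4; the closest known reaction type is the oxazaborolidinium-catalysed enantioselective Diels–Alder reaction of 2-substituted acroleins with acyclic dienes. The cyclohexene ring is closed by intermolecular suprafacial [4+2] addition, the CH2(β)–C13 bond running ahead of the Cα–C10 bond. The regiochemistry (quaternary carbon next to C10) should follow from the terminal alkyl substituent on C10, which outweighs the internal C11 methyl group as in other 1,2-dialkyl dienes, and from the preference of the leading bond for the unhindered CH2 terminus. The quaternary centre C6 (S) is set by the catalyst, whose phenyl group covers the Si face of the α-carbon so that the diene adds to the Re face; the ring centre C1 (R in 6, S once the formyl group has become methyl) is set by formyl-endo approach, which places the outside substituent of the (E)-configured C10 cis to the formyl group. The step therefore needs regio-, endo- and facial selectivity, plus chemoselectivity for the only conjugated diene; the isolated trisubstituted alkenes and the acetate should be inert at −78 °C.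

Step 5
Reactants: 6 (2E,6E)-9-[(1R,6S)-6-formyl-2,6-dimethylcyclohex-2-en-1-yl]-3,7-dimethylnona-2,6-dien-1-yl acetate
Product: 8 (2E,6E)-3,7-dimethyl-9-[(1S)-2,6,6-trimethylcyclohex-2-en-1-yl]nona-2,6-dien-1-ol, via hydroxy hydrazone 7 (not isolated)
Conditions: N2H4·H2O, diethylene glycol, 120 °C; then KOH, 200 °C (water and excess hydrazine distilled off)
Reagents that add atoms: none
Why: Wolff–Kishner reduction (Huang–Minlon procedure) should turn the formyl group into the second methyl group on C6, which thereby stops being a stereocentre, while hydrazine cleaves the acetate and the ring stereocentre, not being α to the carbonyl group, cannot epimerise.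

Step 6
Reactants: 8 (2E,6E)-3,7-dimethyl-9-[(1S)-2,6,6-trimethylcyclohex-2-en-1-yl]nona-2,6-dien-1-ol
Product: 9 [(2S,3S)-3-methyl-3-{(3E)-4-methyl-6-[(1S)-2,6,6-trimethylcyclohex-2-en-1-yl]hex-3-en-1-yl}oxiran-2-yl]methanol
Conditions: Ti(OiPr)4 (10 mol%), L-(+)-diethyl tartrate (12 mol%), t-BuOOH (anhydrous, decane), 4 Å molecular sieves, CH2Cl2, −20 °C
Reagents that add atoms: tert-butyl hydroperoxide CC(C)(C)OO
Why: Sharpless asymmetric epoxidation should epoxidise only the allylic alcohol alkene, and the L-(+)-tartrate ligand should deliver oxygen to the face that gives the (2S,3S)-epoxide under reagent control, independent of the remote ring centre.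

Step 7
Reactants: 9 [(2S,3S)-3-methyl-3-{(3E)-4-methyl-6-[(1S)-2,6,6-trimethylcyclohex-2-en-1-yl]hex-3-en-1-yl}oxiran-2-yl]methanol
Product: 10 (2R,3S)-2-(chloromethyl)-3-methyl-3-{(3E)-4-methyl-6-[(1S)-2,6,6-trimethylcyclohex-2-en-1-yl]hex-3-en-1-yl}oxirane (same spatial arrangement as 9; the descriptor at C2 changes by priority only)
Conditions: PPh3, CCl4, NaHCO3, reflux
Reagents that add atoms: carbon tetrachloride ClC(Cl)(Cl)Cl
Why: The Appel reaction under buffered neutral conditions should replace the primary hydroxyl group by chloride without opening the epoxide or touching either stereocentre.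

Step 8
Reactants: 10 (2R,3S)-2-(chloromethyl)-3-methyl-3-{(3E)-4-methyl-6-[(1S)-2,6,6-trimethylcyclohex-2-en-1-yl]hex-3-en-1-yl}oxirane
Product: 12 (3S,6E)-3,7-dimethyl-9-[(1S)-2,6,6-trimethylcyclohex-2-en-1-yl]non-6-en-1-yn-3-ol, via lithium chlorovinyl alkoxide 11 (not isolated)
Conditions: n-BuLi (3.2 equiv), THF, −40 °C; aq. NH4Cl
Reagents that add atoms: none
Why: Base-induced double elimination of a 2,3-epoxy chloride (lithiation at the chloromethyl carbon opens the epoxide to the chlorovinyl alkoxide, dehydrochlorination then gives the acetylide) should deliver the tertiary propargylic alcohol with the C–O bond of the carbinol carbon intact, so the configuration set in step 6 is kept.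

Step 9
Reactants: 13 4-bromo-3-iodophenol
Product: 14 (4-bromo-3-iodophenoxy)tri(propan-2-yl)silane
Conditions: iPr3SiCl, imidazole, DMF, rt
Reagents that add atoms: chlorotri(propan-2-yl)silane CC(C)[Si](Cl)(C(C)C)C(C)C
Why: Silylation of the phenol gives a triisopropylsilyl ether that should survive amine and carbonate bases and is removed by fluoride at the end.

Step 10
Reactants: 12 (3S,6E)-3,7-dimethyl-9-[(1S)-2,6,6-trimethylcyclohex-2-en-1-yl]non-6-en-1-yn-3-ol; 14 (4-bromo-3-iodophenoxy)tri(propan-2-yl)silane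
Product: 15 (3S,6E)-1-{2-bromo-5-[tri(propan-2-yl)silyloxy]phenyl}-3,7-dimethyl-9-[(1S)-2,6,6-trimethylcyclohex-2-en-1-yl]non-6-en-1-yn-3-ol
Conditions: Pd(PPh3)2Cl2 (3 mol%), CuI (5 mol%), Et3N, THF, rt
Reagents that add atoms: none
Why: In the Sonogashira coupling zerovalent palladium should insert into the C–I bond and leave the neighbouring C–Br bond alone at room temperature, and the free tertiary alcohol is tolerated.

Step 11
Reactants: 15 (3S,6E)-1-{2-bromo-5-[tri(propan-2-yl)silyloxy]phenyl}-3,7-dimethyl-9-[(1S)-2,6,6-trimethylcyclohex-2-en-1-yl]non-6-en-1-yn-3-ol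
Product: 16 (1Z,3S,6E)-1-{2-bromo-5-[tri(propan-2-yl)silyloxy]phenyl}-3,7-dimethyl-9-[(1S)-2,6,6-trimethylcyclohex-2-en-1-yl]nona-1,6-dien-3-ol
Conditions: H2 (1 atm), Pd/CaCO3 poisoned with Pb(OAc)2, quinoline, EtOAc, rt
Reagents that add atoms: none
Why: Lindlar-type semi-hydrogenation adds H2 syn to the alkyne and should give the (Z)-alkene, which brings the tertiary hydroxyl group within reach of the C–Br carbon, while the poisoned catalyst leaves the trisubstituted alkenes and the aryl bromide untouched.

Step 12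
Reactants: 16 (1Z,3S,6E)-1-{2-bromo-5-[tri(propan-2-yl)silyloxy]phenyl}-3,7-dimethyl-9-[(1S)-2,6,6-trimethylcyclohex-2-en-1-yl]nona-1,6-dien-3-ol
Product: 17 {[(2S)-2-methyl-2-{(3E)-4-methyl-6-[(1S)-2,6,6-trimethylcyclohex-2-en-1-yl]hex-3-en-1-yl}-2H-chromen-6-yl]oxy}tri(propan-2-yl)silane
Conditions: Pd(OAc)2 (5 mol%), 2-(di-tert-butylphosphino)-1,1'-binaphthyl (6 mol%), Cs2CO3, toluene, 80 °C
Reagents that add atoms: none
Why: Intramolecular Buchwald–Hartwig aryl etherification (oxidative addition of zerovalent palladium into C–Br, alkoxide binding, C–O reductive elimination driven by the bulky phosphine) should close the pyran ring through the tertiary alkoxide, which has no β-hydrogen, and since no bond at the carbinol carbon is broken its configuration is retained.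

Step 13
Reactants: 17 {[(2S)-2-methyl-2-{(3E)-4-methyl-6-[(1S)-2,6,6-trimethylcyclohex-2-en-1-yl]hex-3-en-1-yl}-2H-chromen-6-yl]oxy}tri(propan-2-yl)silane
Product: 18 (2S)-2-methyl-2-{(3E)-4-methyl-6-[(1S)-2,6,6-trimethylcyclohex-2-en-1-yl]hex-3-en-1-yl}-2H-chromen-6-ol
Conditions: Bu4NF, THF, 0 °C; aq. NH4Cl
Reagents that add atoms: none
Why: Fluoride-induced desilylation of the aryl silyl ether is mild and basic, so the acid-sensitive chromene and the alkenes should be unaffected.

**Compound list**

1 | (2E,6E)-farnesyl acetate | CC(C)=CCC/C(C)=C/CC/C(C)=C/COC(C)=O | starting material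
2 | (2E,6E,10E)-12-hydroxy-3,7,11-trimethyldodeca-2,6,10-trien-1-yl acetate | OC/C(C)=C/CC/C(C)=C/CC/C(C)=C/COC(C)=O | intermediate
3 | (2E,6E,10E)-3,7,11-trimethyl-12-oxododeca-2,6,10-trien-1-yl acetate | O=C/C(C)=C/CC/C(C)=C/CC/C(C)=C/COC(C)=O | intermediate
4 | (2E,6E,10E)-3,7,11-trimethyltrideca-2,6,10,12-tetraen-1-yl acetate | C=C/C(C)=C/CC/C(C)=C/CC/C(C)=C/COC(C)=O | intermediate
5 | methacrolein (2-methylprop-2-enal) | CC(=C)C=O | starting material
6 | (2E,6E)-9-[(1R,6S)-6-formyl-2,6-dimethylcyclohex-2-en-1-yl]-3,7-dimethylnona-2,6-dien-1-yl acetate | CC1=CCC[C@](C)(C=O)[C@@H]1CC/C(C)=C/CC/C(C)=C/COC(C)=O | intermediate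
7 | (2E,6E)-9-[(1R,6S)-6-[(E)-hydrazinylidenemethyl]-2,6-dimethylcyclohex-2-en-1-yl]-3,7-dimethylnona-2,6-dien-1-ol | CC1=CCC[C@](C)(/C=N/N)[C@@H]1CC/C(C)=C/CC/C(C)=C/CO | intermediate (not isolated)
8 | (2E,6E)-3,7-dimethyl-9-[(1S)-2,6,6-trimethylcyclohex-2-en-1-yl]nona-2,6-dien-1-ol | CC1=CCCC(C)(C)[C@@H]1CC/C(C)=C/CC/C(C)=C/CO | intermediate
9 | [(2S,3S)-3-methyl-3-{(3E)-4-methyl-6-[(1S)-2,6,6-trimethylcyclohex-2-en-1-yl]hex-3-en-1-yl}oxiran-2-yl]methanol | CC1=CCCC(C)(C)[C@@H]1CC/C(C)=C/CC[C@]2(C)O[C@H]2CO | intermediate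
10 | (2R,3S)-2-(chloromethyl)-3-methyl-3-{(3E)-4-methyl-6-[(1S)-2,6,6-trimethylcyclohex-2-en-1-yl]hex-3-en-1-yl}oxirane | CC1=CCCC(C)(C)[C@@H]1CC/C(C)=C/CC[C@]2(C)O[C@H]2CCl | intermediate
11 | lithium (3S,6E)-1-chloro-3,7-dimethyl-9-[(1S)-2,6,6-trimethylcyclohex-2-en-1-yl]nona-1,6-dien-3-olate (C1=C2 geometry not fixed; either isomer eliminates) | CC1=CCCC(C)(C)[C@@H]1CC/C(C)=C/CC[C@](C)([O-])C=CCl.[Li+] | intermediate (not isolated)
12 | (3S,6E)-3,7-dimethyl-9-[(1S)-2,6,6-trimethylcyclohex-2-en-1-yl]non-6-en-1-yn-3-ol | CC1=CCCC(C)(C)[C@@H]1CC/C(C)=C/CC[C@](C)(O)C#C | intermediate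
13 | 4-bromo-3-iodophenol | Oc1ccc(Br)c(I)c1 | starting material
14 | (4-bromo-3-iodophenoxy)tri(propan-2-yl)silane | CC(C)[Si](Oc1ccc(Br)c(I)c1)(C(C)C)C(C)C | intermediate
15 | (3S,6E)-1-{2-bromo-5-[tri(propan-2-yl)silyloxy]phenyl}-3,7-dimethyl-9-[(1S)-2,6,6-trimethylcyclohex-2-en-1-yl]non-6-en-1-yn-3-ol | CC1=CCCC(C)(C)[C@@H]1CC/C(C)=C/CC[C@](C)(O)C#Cc1cc(O[Si](C(C)C)(C(C)C)C(C)C)ccc1Br | intermediate
16 | (1Z,3S,6E)-1-{2-bromo-5-[tri(propan-2-yl)silyloxy]phenyl}-3,7-dimethyl-9-[(1S)-2,6,6-trimethylcyclohex-2-en-1-yl]nona-1,6-dien-3-ol | CC1=CCCC(C)(C)[C@@H]1CC/C(C)=C/CC[C@](C)(O)/C=C\c1cc(O[Si](C(C)C)(C(C)C)C(C)C)ccc1Br | intermediate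
17 | {[(2S)-2-methyl-2-{(3E)-4-methyl-6-[(1S)-2,6,6-trimethylcyclohex-2-en-1-yl]hex-3-en-1-yl}-2H-chromen-6-yl]oxy}tri(propan-2-yl)silane | CC1=CCCC(C)(C)[C@@H]1CC/C(C)=C/CC[C@@]1(C)C=Cc2cc(O[Si](C(C)C)(C(C)C)C(C)C)ccc2O1 | intermediate
18 | (2S)-2-methyl-2-{(3E)-4-methyl-6-[(1S)-2,6,6-trimethylcyclohex-2-en-1-yl]hex-3-en-1-yl}-2H-chromen-6-ol | CC1=CCCC(C)(C)[C@@H]1CC/C(C)=C/CC[C@@]1(C)C=Cc2cc(O)ccc2O1 | target

**Step count and risks**

Total step count: 13. Longest linear sequence: 12 (steps 1 to 8, then 10 to 13); step 9 is a one-step side branch.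

Steps most likely to fail:

Step 4. What may go wrong: loss of regiocontrol through the directing effect of the internal C11 methyl group; incomplete endo or facial discrimination, either of which lowers the enantiomeric purity of the ring centre once C6 is made symmetric; acid-initiated cation–olefin or carbonyl-ene cyclisation of the polyene. Fallback, replacing asymmetric catalysis by an achiral promoter and resolution through covalent diastereomers (it answers the stereochemical and acid-sensitivity failure modes, not a regiochemical one): it sets out from 4 and 5. Me2AlCl in CH2Cl2 at −78 °C should give the racemic formyl-cis adduct F1. Condensation with (1R,2R)-N,N'-dimethyl-1,2-diphenylethane-1,2-diamine (4 Å molecular sieves, Et2O) should give two diastereomeric aminals, which are separated by chromatography into the wanted (1R,6S)-aminal F2 and the diastereomeric (1S,6R)-aminal F3, the latter being discarded. Mild hydrolysis of F2 (dilute aq. HCl, Et2O, 0 °C) returns to the route at 6.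

Step 12. What may go wrong: β-carbon elimination or ionisation of the tertiary allylic alkoxide on palladium, slow oxidative addition into the electron-rich C–Br bond, and reductive debromination. The same detour also covers over-reduction or debromination in step 11. Fallback, closing the ring at the chroman oxidation level and introducing the C3=C4 double bond afterwards: it sets out from 15. Diimide (2-nitrobenzenesulfonohydrazide, Et3N, CH2Cl2, rt, excess) should saturate the alkyne and leave the trisubstituted alkenes, giving the saturated bromoaryl alcohol F4. The same etherification (Pd(OAc)2, 2-(di-tert-butylphosphino)-1,1'-binaphthyl, Cs2CO3, toluene, 80 °C), now on the saturated tether for which it is best established, should give the silyl-protected (2S)-chroman F5. Benzylic dehydrogenation with DDQ in 1,4-dioxane at reflux returns to the route at 17.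

Step 5. What may go wrong: incomplete hydrazone formation at the neopentyl formyl group, azine formation, and base-mediated migration of the ring double bond at 200 °C. Fallback, replacing the one-pot deoxygenation by reduction, activation and hydride displacement: it sets out from 6. NaBH4 in EtOH at 0 °C should give the neopentyl alcohol F6 with the acetate intact. MsCl and Et3N in CH2Cl2 at 0 °C give the mesylate F7. LiEt3BH in THF at reflux should displace the mesylate by hydride and cleave the acetate in the same operation, returning to the route at 8.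

**Further compounds**

F1 | step 4 | racemic formyl-cis Diels–Alder adduct, (1R,6S) and (1S,6R) enantiomers of 6 | CC1=CCC[C@](C)(C=O)[C@@H]1CC/C(C)=C/CC/C(C)=C/COC(C)=O.CC1=CCC[C@@](C)(C=O)[C@H]1CC/C(C)=C/CC/C(C)=C/COC(C)=O
F2 | step 4 | (2E,6E)-9-[(1R,6S)-6-[(4R,5R)-1,3-dimethyl-4,5-diphenylimidazolidin-2-yl]-2,6-dimethylcyclohex-2-en-1-yl]-3,7-dimethylnona-2,6-dien-1-yl acetate | CC1=CCC[C@](C)(C2N(C)[C@H](c3ccccc3)[C@@H](c3ccccc3)N2C)[C@@H]1CC/C(C)=C/CC/C(C)=C/COC(C)=O
F3 | step 4 | (2E,6E)-9-[(1S,6R)-6-[(4R,5R)-1,3-dimethyl-4,5-diphenylimidazolidin-2-yl]-2,6-dimethylcyclohex-2-en-1-yl]-3,7-dimethylnona-2,6-dien-1-yl acetate (discarded diastereomer) | CC1=CCC[C@@](C)(C2N(C)[C@H](c3ccccc3)[C@@H](c3ccccc3)N2C)[C@H]1CC/C(C)=C/CC/C(C)=C/COC(C)=O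
F4 | step 12 | (3S,6E)-1-{2-bromo-5-[tri(propan-2-yl)silyloxy]phenyl}-3,7-dimethyl-9-[(1S)-2,6,6-trimethylcyclohex-2-en-1-yl]non-6-en-3-ol | CC1=CCCC(C)(C)[C@@H]1CC/C(C)=C/CC[C@](C)(O)CCc1cc(O[Si](C(C)C)(C(C)C)C(C)C)ccc1Br
F5 | step 12 | {[(2S)-2-methyl-2-{(3E)-4-methyl-6-[(1S)-2,6,6-trimethylcyclohex-2-en-1-yl]hex-3-en-1-yl}-3,4-dihydro-2H-chromen-6-yl]oxy}tri(propan-2-yl)silane | CC1=CCCC(C)(C)[C@@H]1CC/C(C)=C/CC[C@@]1(C)CCc2cc(O[Si](C(C)C)(C(C)C)C(C)C)ccc2O1
F6 | step 5 | (2E,6E)-9-[(1R,6S)-6-(hydroxymethyl)-2,6-dimethylcyclohex-2-en-1-yl]-3,7-dimethylnona-2,6-dien-1-yl acetate | CC1=CCC[C@](C)(CO)[C@@H]1CC/C(C)=C/CC/C(C)=C/COC(C)=O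
F7 | step 5 | (2E,6E)-9-[(1R,6S)-6-(methanesulfonyloxymethyl)-2,6-dimethylcyclohex-2-en-1-yl]-3,7-dimethylnona-2,6-dien-1-yl acetate | CC1=CCC[C@](C)(COS(C)(=O)=O)[C@@H]1CC/C(C)=C/CC/C(C)=C/COC(C)=O
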